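Read amounts as percent of the electrophile charged, and ask what the electrophile can have become by the end of each flask.

all flasks: electrophile 0.082 M; nucleophile 1.05 equiv
- Saturday's: free base 0.51 equiv; scavenger 0.30 equiv; run made earlier
- birch: free base 0.400 equiv; scavenger 0.300 equiv; time 25 h
- elm: free base 1.20 equiv; scavenger 0.300 equiv; time 25 h
- alder: free base 4.00 equiv; scavenger 0.300 equiv; time 25 h

- Saturday's (time / h: target / %, electrophile / %): 1.33: 2.2, 97.8; 2.50: 5.8, 93.9; 5.00: 11.8, 86.8; 10.0: 18.0, 80.6; 20.0: 31.8, 66.6

(readings scatter by 1 percentage point)

- "hardly changes" means that all values lie within two and a half points (for a concentration: within two and a half percent of the largest)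
- no earlier run changes the charge of free base; that part of a forecast is a guess

* amount of target at the end, in percent of the electrophile charged for birch, elm, alder, in this order
* how the row runs (hardly changes / rises, then falls / rises all the way / falls, then rises / falls all the way)

Take the main step first: electrophile and nucleophile give target, with the electrophile as limiting reagent by charge. Count half-lives. Saturday's reading puts c(electrophile) at 66.6 % after 20.0 h, so read 34.1 h as the electrophile half-life, the time in which c(electrophile) drops by a factor of 2 at Saturday's pace. The asked 25 h then hold 0.733 half-lives, which leave 60.2 % and turn over 39.8 %. Assume, as my own guess, that free base leaves this pace alone, since no earlier run varies it; the main step then gives that same ceiling for birch, elm and alder.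

Now add one loss. Saturday's target and electrophile at 20.0 h fall short of the charge by 1.6 percentage points, a reading close to its scatter. Suppose free base consumes target, so that the gap scales with the base charge and with the square of time. The reckoned loss at the end is then 2 points for birch, 5.9 points for elm and 20 points for alder, which takes my estimate of target to 37.8 %, 33.9 % and 20.2 %.

Add the rest: the main step uses nucleophile and electrophile one to one, and the half-life comes from the reading at 20.0 h, taken with that fall under way, so leave these estimates as they stand.

The forecast gives 31 %, 60 % and 78 %, a row that rises all the way, on its declared guess that “the rate grows with base”. Here it parts from my reckoning, whose row falls: its alder value stands above my ceiling.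

The flask gives 36.9 %, 26.6 % and 10.1 % of target in birch, elm and alder, a row that falls all the way.

    acid set free + free base ⇌ idle adduct, settled at all times (K = 4.10 M⁻¹)
    acid set free + free base ⇌ salt of the base, settled at all times (K = 37000 M⁻¹)
    free base + target → over-reaction product (k = 0.420 M⁻¹ h⁻¹)
    nucleophile + acid set free ⇌ protonated nucleophile, settled at all times (K = 250 M⁻¹)
    acid set free + scavenger → scavenged by-product (k = 6.70 M⁻¹ h⁻¹)
    electrophile + nucleophile → acid set free + target (k = 0.300 M⁻¹ h⁻¹)

Electrophile left at the end stands at 60.8 %, 60.4 % and 60.4 % in birch, elm and alder, against the 60.2 % counted, while over-reaction product stands at 2.28 %, 12.9 % and 29.5 %. Run the count to 12.5 h in alder: 0.367 half-lives leave 77.6 %, and the flask holds 75.5 %.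

The runs come from a simulation for substances that don't exist, noise included.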